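The synthesis rests on disconnecting ring A (C1–C2–O3–C4–C5) of the 3,7-dioxabicyclo[3.3.0]octane at C1–C2 and C4–C5. The structural feature used is that the C2–O3–C4 unit bridges the C1–C5 fusion bond: an aryl carbonyl ylide (guaiacyl CH=O(+)–CH2(−)) can therefore add across C1=C5 of a ring-B butenolide in which C8 is the lactone carbonyl and an enol acetate at C1 already carries the tertiary oxygen. One [3+2] cycloaddition closes ring A, forms both C–C bonds and sets C1, C2 and C5 from the single stereocentre C6. Its precursors are (S)-3-acetoxy-5-veratrylfuran-2(5H)-one and the α-chloro (trimethylsilyl)methyl ether of O-allylvanillin.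

Key step: step 6

Remarks on the chemistry

- Atom numbers used throughout: C1 (bridgehead C–O), C2 (guaiacyl CH), O3, C4 (CH2), C5 (bridgehead CH), C6 (veratryl CH), O7, C8.
- Assumption: 4-allyloxy-3-methoxybenzaldehyde (9) is a purchased building block; it is otherwise one step from vanillin, allyl bromide and K2CO3.
- Phenol protection: an allyl ether is used. A benzyl ether would have to be hydrogenolysed next to the benzylic C2–O3 and C6–O7 bonds, which Pd/H2 can cleave in this lignan class. The allyl group keeps the aryl ring electron-rich (needed for the polarity of the dipole) and leaves under neutral Pd(0) conditions.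
- Butenolide: it is made by catalytic asymmetric 2-(ethoxycarbonyl)allylation of veratraldehyde, ozonolysis and enol acetylation. No strongly basic step touches the base-labile γ-aryl butenolide before the cycloaddition.
- Structure check: the configurations of 8 (S at C6), 14 (1R,2R,5R,6S) and 17 (1S,2R,5R,6S) were compared centre by centre and describe the same spatial arrangement; no structure needed correction. The change of the C1 descriptor is only a CIP priority switch (C8 outranks C2 while it is a carbonyl or lactol carbon).

Route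

Step 1
Reactants: 1 veratraldehyde; 2 ethyl 2-(bromomethyl)acrylate
Product: 5 (S)-5-(3,4-dimethoxyphenyl)-3-methylenedihydrofuran-2(3H)-one, via silyl ether 3 (not isolated), via hydroxy ester 4 (not isolated)
Conditions: CrCl2 (10 mol %), chiral carbazole-bis(oxazoline) ligand (12 mol %), Mn (2 equiv), TMSCl (2 equiv), i-Pr2NEt (cat.), THF, rt; then PPTS, THF/H2O, rt
Reagents that add atoms: none
Why: Catalytic enantioselective Nozaki–Hiyama–Kishi-type 2-(alkoxycarbonyl)allylation of an aromatic aldehyde: the chiral Cr(III)–allyl species (ligand enantiomer chosen to give the S carbinol) adds to one enantiotopic face of the formyl group and sets C6, and after desilylation the γ-hydroxy ester closes to the lactone under mild acid that does not ionise the electron-rich benzylic C–O bond.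

Step 2
Reactants: 5 (S)-5-(3,4-dimethoxyphenyl)-3-methylenedihydrofuran-2(3H)-one
Product: 7 (S)-5-(3,4-dimethoxyphenyl)-3-hydroxyfuran-2(5H)-one, via spiro ozonide 6 (not isolated)
Conditions: O3, CH2Cl2, −78 °C (Sudan Red 7B end point); N2 purge; Me2S, −78 °C → rt
Reagents that add atoms: ozone, [O-][O+]=O
Why: Ozonolysis of a 1,1-disubstituted alkene (Criegee mechanism, reductive work-up): the exocyclic alkene reacts far faster with ozone than the dimethoxyarene, the ozonide formed in the non-participating solvent masks the new carbonyl until excess ozone is purged, and the 2,3-dioxo lactone then tautomerises to the conjugated enol without touching C6.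

Step 3
Reactants: 7 (S)-5-(3,4-dimethoxyphenyl)-3-hydroxyfuran-2(5H)-one
Product: 8 (S)-3-acetoxy-5-(3,4-dimethoxyphenyl)furan-2(5H)-one
Conditions: Ac2O (1.2 equiv), pyridine (1.5 equiv), CH2Cl2, 0 °C
Reagents that add atoms: acetic anhydride, CC(=O)OC(C)=O
Why: O-Acylation of the acidic enol of an α-keto lactone with an anhydride under weakly basic conditions; pyridine is too weak a base to remove the γ-hydrogen, so C6 keeps its configuration.

Step 4
Reactants: 9 4-allyloxy-3-methoxybenzaldehyde; 10 (trimethylsilyl)methanol (2.3 equiv)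
Product: 11 4-allyloxy-3-methoxybenzaldehyde bis[(trimethylsilyl)methyl] acetal
Conditions: TsOH·H2O (2 mol %), cyclohexane, reflux, Dean–Stark
Reagents that add atoms: none
Why: Acid-catalysed acetalisation driven by azeotropic removal of water; the allyl ether and the C–Si bonds are inert to catalytic sulfonic acid.

Step 5
Reactants: 11 4-allyloxy-3-methoxybenzaldehyde bis[(trimethylsilyl)methyl] acetal
Product: 12 chloro(4-allyloxy-3-methoxyphenyl)methyl (trimethylsilyl)methyl ether (racemic)
Conditions: AcCl (1.1 equiv), ZnBr2 (cat.), CH2Cl2, 0 °C → rt; volatiles removed, crude 12 used at once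
Reagents that add atoms: acetyl chloride, CC(Cl)=O
Why: Acetal–acyl halide exchange, the classical α-chloro ether synthesis: one alkoxy group is acylated and leaves as its acetate, and chloride captures the p-alkoxy-stabilised oxocarbenium ion; the chloride carbon is racemic, which is irrelevant because it becomes the planar ylide carbon.

Step 6
Reactants: 8 (S)-3-acetoxy-5-(3,4-dimethoxyphenyl)furan-2(5H)-one; 12 chloro(4-allyloxy-3-methoxyphenyl)methyl (trimethylsilyl)methyl ether
Product: 14 (1R,2R,5R,6S)-1-acetoxy-2-(4-allyloxy-3-methoxyphenyl)-6-(3,4-dimethoxyphenyl)-3,7-dioxabicyclo[3.3.0]octan-8-one, via carbonyl ylide 13 (not isolated)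
Conditions: CsF (6 equiv, dried), MeCN, 0 °C → rt; crude 12 (3 equiv) added slowly to 8 (1 equiv)
Reagents that add atoms: none
Why: Fluoride attacks silicon of 12 (in equilibrium with its oxocarbenium chloride ion pair), fluorotrimethylsilane and chloride leave in a 1,3-elimination, and the non-stabilised carbonyl ylide 13 adds as the 4π partner across the electron-poor C1=C5 bond of 8 in a concerted, suprafacial [3+2] cycloaddition. The closest known reaction is the cycloaddition of carbonyl ylides made by this silicon-based 1,3-elimination with acrylates, fumarates and enones, which gives tetrahydrofurans. Ring A (C1–C2–O3–C4–C5) closes by intermolecular [3+2] annulation onto the butenolide, and because both new bonds (C1–C2 and C4–C5) form on one face the 5/5 fusion is cis. C5 and C1 are set by attack on the face opposite the veratryl group at C6, the only stereocentre of 8 and the direct neighbour of C5, and are tied to each other by suprafaciality; C2 is set by the exo transition state, in which the outward (E-type) aryl group of the ylide and the ylide oxygen point away from the lactone ring. The step needs regioselectivity (CH2 terminus C4 to C5, aryl-bearing terminus C2 to C1), and the substrate pair secures it by polarisation: the p-alkoxyaryl group carries the cationic character of the dipole at C2, so C4 is the nucleophilic end and goes to the β-carbon C5, where the LUMO coefficient of the α-acyloxy enoate is largest. Heterogeneous CsF, slow addition of 12 and 8 as the limiting partner keep the base-labile C6–H and the enol acetate intact until the ylide is trapped.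

Step 7
Reactants: 14 (1R,2R,5R,6S)-1-acetoxy-2-(4-allyloxy-3-methoxyphenyl)-6-(3,4-dimethoxyphenyl)-3,7-dioxabicyclo[3.3.0]octan-8-one
Product: 15 (1R,2R,5R,6S)-2-(4-allyloxy-3-methoxyphenyl)-6-(3,4-dimethoxyphenyl)-3,7-dioxabicyclo[3.3.0]octane-1,8-diol (lactol, both C8 epimers)
Conditions: DIBAL-H (5 equiv), CH2Cl2, −78 → −40 °C; Rochelle salt
Reagents that add atoms: none
Why: Hydride reduction with DIBAL-H: the lactone stops at the tetrahedral aluminium hemiacetal at low temperature (lactol on work-up) and the tertiary acetate is reduced off in the same operation; no stereocentre of the bicycle is touched and the C8 epimers converge in step 8.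

Step 8
Reactants: 15 (1R,2R,5R,6S)-2-(4-allyloxy-3-methoxyphenyl)-6-(3,4-dimethoxyphenyl)-3,7-dioxabicyclo[3.3.0]octane-1,8-diol
Product: 16 (1S,2R,5R,6S)-2-(4-allyloxy-3-methoxyphenyl)-6-(3,4-dimethoxyphenyl)-3,7-dioxabicyclo[3.3.0]octan-1-ol
Conditions: Et3SiH (5 equiv), BF3·OEt2 (2.5 equiv), CH2Cl2, −78 → −30 °C; aq. NaHCO3
Reagents that add atoms: none
Why: Ionic hydrogenation of a lactol: BF3 ionises the hemiacetal to the cyclic oxocarbenium ion, which forms far more readily at low temperature than a cation from the benzylic ether bonds or from the tertiary C1–OH (flanked by two C–O bonds), and triethylsilane delivers hydride to C8.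

Step 9
Reactants: 16 (1S,2R,5R,6S)-2-(4-allyloxy-3-methoxyphenyl)-6-(3,4-dimethoxyphenyl)-3,7-dioxabicyclo[3.3.0]octan-1-ol
Product: 17 (1S,2R,5R,6S)-6-(3,4-dimethoxyphenyl)-2-(4-hydroxy-3-methoxyphenyl)-3,7-dioxabicyclo[3.3.0]octan-1-ol (CNP0141816.1)
Conditions: Pd(PPh3)4 (5 mol %), morpholine (5 equiv), THF, rt
Reagents that add atoms: none
Why: Tsuji–Trost-type deallylation: Pd(0) ionises the aryl allyl ether to a π-allyl complex and the phenoxide, and morpholine takes up the allyl group; the neutral conditions leave the benzylic C–O bonds and the tertiary alcohol untouched.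

Compound list

1 | veratraldehyde (3,4-dimethoxybenzaldehyde) | COc1ccc(C=O)cc1OC | starting material
2 | ethyl 2-(bromomethyl)acrylate | C=C(CBr)C(=O)OCC | starting material
3 | ethyl (S)-4-(3,4-dimethoxyphenyl)-2-methylene-4-(trimethylsilyloxy)butanoate | C=C(C[C@H](O[Si](C)(C)C)c1ccc(OC)c(OC)c1)C(=O)OCC | intermediate (not isolated)
4 | ethyl (S)-4-(3,4-dimethoxyphenyl)-4-hydroxy-2-methylenebutanoate | C=C(C[C@H](O)c1ccc(OC)c(OC)c1)C(=O)OCC | intermediate (not isolated)
5 | (S)-5-(3,4-dimethoxyphenyl)-3-methylenedihydrofuran-2(3H)-one | C=C1C[C@@H](c2ccc(OC)c(OC)c2)OC1=O | intermediate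
6 | (8S)-8-(3,4-dimethoxyphenyl)-1,2,4,7-tetraoxaspiro[4.4]nonan-6-one (spiro ozonide, both spiro epimers) | O=C1O[C@H](c2ccc(OC)c(OC)c2)CC12OCOO2 | intermediate (not isolated)
7 | (S)-5-(3,4-dimethoxyphenyl)-3-hydroxyfuran-2(5H)-one (enol form of the 2,3-dione) | OC1=C[C@@H](c2ccc(OC)c(OC)c2)OC1=O | intermediate
8 | (S)-3-acetoxy-5-(3,4-dimethoxyphenyl)furan-2(5H)-one | CC(=O)OC1=C[C@@H](c2ccc(OC)c(OC)c2)OC1=O | intermediate
9 | 4-allyloxy-3-methoxybenzaldehyde (O-allylvanillin) | C=CCOc1ccc(C=O)cc1OC | starting material
10 | (trimethylsilyl)methanol | C[Si](C)(C)CO | starting material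
11 | 4-allyloxy-3-methoxybenzaldehyde bis[(trimethylsilyl)methyl] acetal | C=CCOc1ccc(C(OC[Si](C)(C)C)OC[Si](C)(C)C)cc1OC | intermediate
12 | chloro(4-allyloxy-3-methoxyphenyl)methyl (trimethylsilyl)methyl ether (racemic) | C=CCOc1ccc(C(Cl)OC[Si](C)(C)C)cc1OC | intermediate
13 | carbonyl ylide, (4-allyloxy-3-methoxybenzylidene)oxonium methylide | C=CCOc1ccc(C=[O+][CH2-])cc1OC | intermediate (not isolated)
14 | (1R,2R,5R,6S)-1-acetoxy-2-(4-allyloxy-3-methoxyphenyl)-6-(3,4-dimethoxyphenyl)-3,7-dioxabicyclo[3.3.0]octan-8-one (cis-fused, both aryl groups exo) | CC(=O)O[C@]12C(=O)O[C@H](c3ccc(OC)c(OC)c3)[C@H]1CO[C@@H]2c1ccc(OCC=C)c(OC)c1 | intermediate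
15 | (1R,2R,5R,6S)-2-(4-allyloxy-3-methoxyphenyl)-6-(3,4-dimethoxyphenyl)-3,7-dioxabicyclo[3.3.0]octane-1,8-diol (lactol, both C8 epimers) | O[C@]12C(O)O[C@H](c3ccc(OC)c(OC)c3)[C@H]1CO[C@@H]2c1ccc(OCC=C)c(OC)c1 | intermediate
16 | (1S,2R,5R,6S)-2-(4-allyloxy-3-methoxyphenyl)-6-(3,4-dimethoxyphenyl)-3,7-dioxabicyclo[3.3.0]octan-1-ol | O[C@]12CO[C@H](c3ccc(OC)c(OC)c3)[C@H]1CO[C@@H]2c1ccc(OCC=C)c(OC)c1 | intermediate
17 | (1S,2R,5R,6S)-6-(3,4-dimethoxyphenyl)-2-(4-hydroxy-3-methoxyphenyl)-3,7-dioxabicyclo[3.3.0]octan-1-ol | O[C@]12CO[C@H](c3ccc(OC)c(OC)c3)[C@H]1CO[C@@H]2c1ccc(O)c(OC)c1 | target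

Total step count: 9. Longest linear sequence: 7 steps (1, 2, 3, 6, 7, 8, 9); the second branch (4, 5) joins at step 6.

Steps most likely to fail

Step 6. What may go wrong:
- the dipole may add with the reverse orientation;
- the aryl group of the ylide may end up endo at C2;
- fluoride may remove the γ-hydrogen at C6 (loss of configuration) or the enol acetyl group before the ylide is trapped;
- the ylide may react with itself.

Fallback: the same two bonds are made one after the other on a tether, without fluoride. It sets out from 8 and 12.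
- Benzophenone-sensitised photoaddition of methanol to 8 (hν 350 nm, MeOH) should place a hydroxymethyl radical on C5 anti to the veratryl group and give (5S)-3-acetoxy-4-(hydroxymethyl)-5-(3,4-dimethoxyphenyl)dihydrofuran-2(3H)-one F1 (4,5-trans, both C3 epimers).
- The primary alcohol is alkylated with chloro ether 12 (i-Pr2NEt, CH2Cl2, 0 °C) to the mixed acetal F2.
- LiHMDS/TMSCl (THF, −78 °C) should give the silyl ketene acetal F3. Catalytic TMSOTf (CH2Cl2, −78 °C) then ionises the acetal to the tethered oxocarbenium ion, which the ketene acetal carbon C1 attacks intramolecularly (Mukaiyama-type addition to an acetal).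
- The tether forces C2 onto the face that carries C4, so the fusion is cis, and the regiochemistry is fixed by connectivity. Reversible ionisation of the p-alkoxybenzylic C2–O3 bond should allow C2 to settle in the exo arrangement.
- The sequence comes back to the route at 14.

Step 8. What may go wrong: the Lewis acid may ionise the benzylic C2–O3 or C6–O7 bonds in competition with the lactol, leading to epimerisation or reductive ring opening. The open hydroxy-aldehyde form may also be reduced at the benzylic carbinol.

Fallback: reduce and re-close instead of ionising. It sets out from 15.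
- NaBH4 (MeOH, 0 °C) should reduce the open form of the lactol to the triol F4.
- MsCl (1.05 equiv) in pyridine at 0 °C sulfonylates the primary C8 hydroxyl to the monomesylate F5.
- On warming, F5 should close ring B by 5-exo-tet displacement by the C6 hydroxyl with retention at C6, the usual diol-to-furofuran closure. The weak base keeps the tertiary C1 hydroxyl from forming an epoxide.
- The sequence comes back to the route at 16.

Step 1. What may go wrong: the chromium cycle may stall, or the enantioselectivity may be only moderate with this electron-rich aldehyde.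

Fallback: set C6 by asymmetric ketone reduction. It sets out from 1 and 2.
- Zinc-mediated Barbier allylation (Zn, THF/aq. NH4Cl) should give the racemic hydroxy ester F6.
- Activated MnO2 (CH2Cl2, rt) oxidises the benzylic alcohol to the aryl ketone F7 under neutral conditions.
- Corey–Bakshi–Shibata reduction ((R)-Me-CBS, catecholborane, toluene, −78 °C) should return the (S)-alcohol 4, which lactonises with PPTS.
- The sequence comes back to the route at 5.

Further compounds

F1 | step 6 | (5S)-3-acetoxy-4-(hydroxymethyl)-5-(3,4-dimethoxyphenyl)dihydrofuran-2(3H)-one (4,5-trans) | CC(=O)OC1C(=O)O[C@H](c2ccc(OC)c(OC)c2)[C@H]1CO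
F2 | step 6 | mixed acetal of F1 with 12, (5S)-3-acetoxy-4-{[(4-allyloxy-3-methoxyphenyl)((trimethylsilyl)methoxy)methoxy]methyl}-5-(3,4-dimethoxyphenyl)dihydrofuran-2(3H)-one | CC(=O)OC1C(=O)O[C@H](c2ccc(OC)c(OC)c2)[C@H]1COC(OC[Si](C)(C)C)c1ccc(OCC=C)c(OC)c1
F3 | step 6 | trimethylsilyl ketene acetal of F2 (3-acetoxy-2-(trimethylsilyloxy)-4,5-dihydrofuran) | CC(=O)OC1=C(O[Si](C)(C)C)O[C@H](c2ccc(OC)c(OC)c2)[C@H]1COC(OC[Si](C)(C)C)c1ccc(OCC=C)c(OC)c1
F4 | step 8 | triol, (2R,3S,4R)-2-(4-allyloxy-3-methoxyphenyl)-4-[(S)-(3,4-dimethoxyphenyl)(hydroxy)methyl]-3-(hydroxymethyl)tetrahydrofuran-3-ol | OC[C@]1(O)[C@@H](c2ccc(OCC=C)c(OC)c2)OC[C@@H]1[C@H](O)c1ccc(OC)c(OC)c1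
F5 | step 8 | primary monomesylate of F4 | CS(=O)(=O)OC[C@]1(O)[C@@H](c2ccc(OCC=C)c(OC)c2)OC[C@@H]1[C@H](O)c1ccc(OC)c(OC)c1
F6 | step 1 | racemic ethyl 4-(3,4-dimethoxyphenyl)-4-hydroxy-2-methylenebutanoate | C=C(CC(O)c1ccc(OC)c(OC)c1)C(=O)OCC
F7 | step 1 | ethyl 4-(3,4-dimethoxyphenyl)-2-methylene-4-oxobutanoate | C=C(CC(=O)c1ccc(OC)c(OC)c1)C(=O)OCC
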